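Numbering (naphthalene skeleton): C1 (CH3, CH2OAc), C2=O, C3, C4, C4a=C8a, C5 (CH3, side chain C1'–C5'), C6 (CH3), C7 (OH), C8=O.
Retrosynthesis: cut (i) C5–C1' together with C6–CH3 (conjugate addition, enolate methylation), (ii) the C8–O ketal bond back to a 2-methoxyphenol, (iii) C1–CH2OH (aldol with formaldehyde), (iv) C1–CH3 and ring A (C4–C4a, C8a–C1; Haworth annulation on 2-methoxy-5-methylphenol); the side chain comes from 4-bromobut-1-yne.
Enabling feature: ring B (C4a, C5, C6, C7, C8, C8a) carries oxygen on C7 and C8, so its 2-hydroxycyclohexa-2,5-dienone is the 1,4-adduct of a carbanion to an o-quinone at C5, which already bears CH3 and therefore cannot rearomatise.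
Forward: ring A is built first; oxidative dearomatisation of ring B then lets the C1 CH2OH close a temporary five-membered ketal on C8 (not in the target), which makes C5 the β-carbon of a dienone; the intact (E)-side chain is added there as a Grignard reagent under chiral copper catalysis, and acid later opens the ketal to the diosphenol.
Stereochemistry: C1 from a chiral Sc catalyst (hydroxymethylation), C5 from the chiral Cu–NHC catalyst (reagent control; C1 is remote), the E olefin from syn-carboalumination; C8 (ketal) and C6 are temporary centres.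

Key step: step 13

Remark: which antipode of each chiral ligand (steps 7 and 13) gives the required sense of induction is assumed to be settled by a test reaction; compounds 1, 2 and 15 are taken as commercial.

Step 1
Reactants: 1 2-methoxy-5-methylphenol; 2 succinic anhydride
Product: 3 4-(4-hydroxy-5-methoxy-2-methylphenyl)-4-oxobutanoic acid
Conditions: AlCl3, PhNO2, 0 °C → rt; aq. HCl
Reagents that add atoms: none
Why: Friedel–Crafts acylation with the anhydride (first stage of a Haworth annulation) should occur para to the phenol oxygen, the only unhindered activated position, because the site para to OMe is blocked by the methyl group.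

Step 2
Reactants: 3 4-(4-hydroxy-5-methoxy-2-methylphenyl)-4-oxobutanoic acid
Product: 4 4-(4-hydroxy-5-methoxy-2-methylphenyl)butanoic acid
Conditions: H2 (3 atm), 10% Pd/C, AcOH, cat. HClO4, 60 °C
Reagents that add atoms: none
Why: Catalytic hydrogenolysis of the electron-rich aryl ketone reduces the benzylic C=O to CH2 (second stage of the Haworth sequence) without touching the acid or the phenol.

Step 3
Reactants: 4 4-(4-hydroxy-5-methoxy-2-methylphenyl)butanoic acid
Product: 5 7-hydroxy-8-methoxy-5-methyl-3,4-dihydronaphthalen-1(2H)-one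
Conditions: P2O5–MeSO3H (as solvent), 40 °C
Reagents that add atoms: none
Why: Intramolecular Friedel–Crafts acylation closes ring A at the only free ortho position of the side chain, which is activated by the adjacent methoxy group.

Step 4
Reactants: 5 7-hydroxy-8-methoxy-5-methyl-3,4-dihydronaphthalen-1(2H)-one
Product: 7 1-methoxy-4,8-dimethyl-5,6-dihydronaphthalen-2-ol, via tertiary alcohol 6 (not isolated)
Conditions: MeMgBr (3 equiv), THF, 0 °C → rt; aq. NH4Cl; then p-TsOH (cat.), toluene, 60 °C
Reagents that add atoms: methylmagnesium bromide, C[Mg]Br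
Why: Grignard 1,2-addition to the tetralone (one equivalent is consumed by the phenol) followed by acid-catalysed E1 dehydration of the tertiary benzylic alcohol gives the endocyclic, arene-conjugated alkene.

Step 5
Reactants: 7 1-methoxy-4,8-dimethyl-5,6-dihydronaphthalen-2-ol
Product: 9 racemic 7-hydroxy-8-methoxy-1,5-dimethyl-3,4-dihydronaphthalen-2(1H)-one, via epoxide 8 (not isolated)
Conditions: mCPBA, CH2Cl2, −10 → 0 °C; then BF3·OEt2 (cat.), 0 °C
Reagents that add atoms: 3-chloroperoxybenzoic acid, OOC(=O)c1cccc(Cl)c1
Why: Prilezhaev epoxidation of the electron-rich trisubstituted styrene and Lewis-acid Meinwald rearrangement (opening to the tertiary benzylic cation, 1,2-hydride shift) give the 2-tetralone; the C1 centre formed here is racemic and is erased in step 6.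

Step 6
Reactants: 9 racemic 7-hydroxy-8-methoxy-1,5-dimethyl-3,4-dihydronaphthalen-2(1H)-one
Product: 10 8-methoxy-1,5-dimethyl-2,7-bis(trimethylsilyloxy)-3,4-dihydronaphthalene
Conditions: TMSOTf (2.5 equiv), Et3N, CH2Cl2, 0 °C
Reagents that add atoms: trimethylsilyl trifluoromethanesulfonate, C[Si](C)(C)OS(=O)(=O)C(F)(F)F
Why: Soft enolisation and silylation under equilibrating conditions should give the arene-conjugated enol silane at the more acidic benzylic C1–H, and the phenol is silylated at the same time.

Step 7
Reactants: 10 8-methoxy-1,5-dimethyl-2,7-bis(trimethylsilyloxy)-3,4-dihydronaphthalene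
Product: 12 (S)-7-hydroxy-1-(hydroxymethyl)-8-methoxy-1,5-dimethyl-3,4-dihydronaphthalen-2(1H)-one, via aryl silyl ether 11 (not isolated)
Conditions: Sc(OTf)3 (10 mol %), chiral 6,6'-bis(1-hydroxy-2,2-dimethylpropyl)-2,2'-bipyridine (12 mol %), aq. HCHO, DME–H2O, −20 °C; aq. citric acid work-up
Reagents that add atoms: formaldehyde, C=O
Why: Catalytic asymmetric Mukaiyama aldol reaction with aqueous formaldehyde (hydroxymethylation of a tetrasubstituted enol silane, a known route to α-hydroxymethyl quaternary ketones): the chiral scandium–bipyridine complex selects the enantiotopic face of the enol silane so that C1 becomes S, and the near-neutral medium avoids retro-aldol loss of formaldehyde.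

Step 8
Reactants: 12 (S)-7-hydroxy-1-(hydroxymethyl)-8-methoxy-1,5-dimethyl-3,4-dihydronaphthalen-2(1H)-one
Product: 13 (1'S)-1'-(hydroxymethyl)-8'-methoxy-1',5'-dimethyl-3',4'-dihydro-1'H-spiro[1,3-dioxolane-2,2'-naphthalen]-7'-ol
Conditions: ethylene glycol, p-TsOH (cat.), benzene, reflux, water separator
Reagents that add atoms: ethylene glycol, OCCO
Why: Acid-catalysed ketalisation with azeotropic removal of water masks the C2 ketone against the Grignard reagent of step 13 and blocks retro-aldol cleavage at C1, whose quaternary nature rules out dehydration.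

Step 9
Reactants: 13 (1'S)-1'-(hydroxymethyl)-8'-methoxy-1',5'-dimethyl-3',4'-dihydro-1'H-spiro[1,3-dioxolane-2,2'-naphthalen]-7'-ol
Product: 14 tricyclic o-quinone monoketal: C7 ketone, C5=C6 and C4a=C8a alkenes, C2 ethylene ketal, C8 mixed ketal (8-OMe and an 8-O–CH2–C1 bridge), 1S, 8-OMe syn to the 1-CH3
Conditions: PhI(OAc)2 (1.1 equiv), CF3CH2OH, −20 °C
Reagents that add atoms: none
Why: λ3-Iodane oxidative dearomatisation of the 2-methoxyphenol: the phenoxenium-type intermediate is trapped at the methoxy-bearing ortho carbon C8 by the peri CH2OH group (five-membered ring), giving the o-quinone monoketal; C8 is a new but temporary stereocentre whose configuration is dictated by C1, because the O–CH2 bridge can only close cis, which leaves OMe syn to the C1 methyl.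

Step 10
Reactants: 15 4-bromobut-1-yne
Product: 17 ethyl (E)-5-bromo-3-methylpent-2-enoate, via alkenylalane 16 (not isolated)
Conditions: Me3Al (2 equiv), Cp2ZrCl2 (0.25 equiv), CH2Cl2, 0 °C → rt; then ClCO2Et, 0 °C
Reagents that add atoms: trimethylaluminium, C[Al](C)C; ethyl chloroformate, CCOC(Cl)=O
Why: Zirconium-catalysed carboalumination adds CH3 and Al syn across the terminal alkyne with CH3 at the internal carbon, and acylation of the alkenylalane with retention fixes the E trisubstituted olefin of the side chain.

Step 11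
Reactants: 17 ethyl (E)-5-bromo-3-methylpent-2-enoate
Product: 18 (E)-5-bromo-3-methylpent-2-en-1-ol
Conditions: DIBAL-H (2.2 equiv), CH2Cl2, −78 °C; aq. sodium potassium tartrate
Reagents that add atoms: none
Why: DIBAL-H 1,2-reduction of the enoate gives the allylic alcohol without touching the alkyl bromide or the olefin geometry.

Step 12
Reactants: 18 (E)-5-bromo-3-methylpent-2-en-1-ol
Product: 19 (E)-[(5-bromo-3-methylpent-2-en-1-yl)oxy](tert-butyl)diphenylsilane
Conditions: t-BuPh2SiCl, imidazole, CH2Cl2, rt
Reagents that add atoms: tert-butyl(chloro)diphenylsilane, CC(C)(C)[Si](Cl)(c1ccccc1)c1ccccc1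
Why: Standard silylation of the primary allylic alcohol gives an ether that tolerates Grignard formation and dilute acid.

Step 13
Reactants: 14 tricyclic o-quinone monoketal; 19 (E)-[(5-bromo-3-methylpent-2-en-1-yl)oxy](tert-butyl)diphenylsilane
Product: 22 conjugate-addition/methylation product: ketals of 14 retained, C7 ketone, C4a=C8a alkene, C5 quaternary (CH3 and (E)-5-(tert-butyldiphenylsilyloxy)-3-methylpent-3-enyl, the chain syn to the 1-CH3), C6 H(CH3) with CH3 anti to the chain, via Grignard reagent 20 (not isolated), via magnesium enolate 21 (not isolated)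
Conditions: 19, Mg, Et2O, rt (gives 20, used at once); 20 (1.3 equiv) added over 1 h to 14, Cu(OTf)2 (5 mol %), chiral imidazolinium salt (NHC precursor, 6 mol %), Et2O, −30 °C; then MeI, DMPU, −30 → 0 °C
Reagents that add atoms: iodomethane, CI
Why: Proposed new method: the closest known reaction type is the Cu/NHC-catalysed asymmetric conjugate addition of Grignard reagents to β-methyl cyclic enones and dienones, here extended to an o-quinone monoketal; the alkylcuprate formed from 20 π-complexes the C5=C6 bond of the O=C7–C6=C5–C4a=C8a dienone, oxidative addition gives a Cu(III) σ/π-allyl species and reductive elimination forms the C5–CH2 bond, leaving magnesium enolate 21, which MeI C-methylates at C6. No ring is closed. Regioselectivity (1,4 at C5, not 1,6 at C8a) is secured by the substrate, because C8a lies between the quaternary C1 and the ketal carbon C8, and because the C8 ketal leaves C7=O as the only activating carbonyl, so that C5, which already carries CH3, becomes a quaternary centre that cannot rearomatise. The new stereocentre C5 is controlled by the chiral NHC–Cu catalyst (the resident centres C1 and C8 are remote from C5 and should exert little bias), the ligand antipode being chosen so that the chain enters on the face syn to the C1 methyl and anti to the O–CH2 bridge. The C6 methyl is expected to enter anti to the new chain, but its configuration is immaterial since C6 becomes sp2 in step 14. The step also needs 1,4- over 1,2-addition and no electron-transfer rearomatisation, which catalytic copper, low temperature and slow addition of 20 are meant to secure, while the dioxolane and the ketal bridge keep the C2 carbonyl and the C1 CH2OH inert.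

Step 14
Reactants: 22 conjugate-addition/methylation product
Product: 23 (1S,5S)-5-[(E)-5-(tert-butyldiphenylsilyloxy)-3-methylpent-3-enyl]-7-hydroxy-1-(hydroxymethyl)-1,5,6-trimethyl-3,4-dihydronaphthalene-2,8(1H,5H)-dione
Conditions: 1 M aq. HCl, THF, rt → 40 °C
Reagents that add atoms: water, O
Why: Acid-catalysed hydrolysis cleaves the mixed ketal at C8 and the dioxolane at C2, and the resulting C7,C8-diketone enolises toward C6 to the conjugated diosphenol, which erases the C6 centre; the tert-butyldiphenylsilyl ether is expected to survive dilute aqueous acid.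

Step 15
Reactants: 23 (1S,5S)-5-[(E)-5-(tert-butyldiphenylsilyloxy)-3-methylpent-3-enyl]-7-hydroxy-1-(hydroxymethyl)-1,5,6-trimethyl-3,4-dihydronaphthalene-2,8(1H,5H)-dione
Product: 25 [(1S,5S)-5-[(E)-5-(tert-butyldiphenylsilyloxy)-3-methylpent-3-enyl]-7-hydroxy-1,5,6-trimethyl-2,8-dioxo-1,2,3,4,5,8-hexahydronaphthalen-1-yl]methyl acetate, via bis-acetate 24 (not isolated)
Conditions: Ac2O (2.5 equiv), pyridine, DMAP (cat.), CH2Cl2, 0 °C; then K2CO3 (cat.), MeOH, −20 °C
Reagents that add atoms: acetic anhydride, CC(=O)OC(C)=O
Why: Acetylation (nucleophilic catalysis by DMAP) esterifies the primary alcohol and the enol, and the enol acetate, a far better acyl donor than the neopentyl-type acetate, is then removed by brief base-catalysed methanolysis.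

Step 16
Reactants: 25 [(1S,5S)-5-[(E)-5-(tert-butyldiphenylsilyloxy)-3-methylpent-3-enyl]-7-hydroxy-1,5,6-trimethyl-2,8-dioxo-1,2,3,4,5,8-hexahydronaphthalen-1-yl]methyl acetate
Product: 26 [(1S,5S)-7-hydroxy-5-[(E)-5-hydroxy-3-methylpent-3-enyl]-1,5,6-trimethyl-2,8-dioxo-1,2,3,4,5,8-hexahydronaphthalen-1-yl]methyl acetate (target)
Conditions: HF·pyridine, THF–pyridine, 0 °C → rt
Reagents that add atoms: none
Why: Fluoride-mediated desilylation under weakly acidic conditions releases the allylic alcohol without cleaving the acetate or disturbing the diosphenol.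

Compound list
1 | 2-methoxy-5-methylphenol | Cc1ccc(OC)c(O)c1 | starting material
2 | succinic anhydride | O=C1CCC(=O)O1 | starting material
3 | 4-(4-hydroxy-5-methoxy-2-methylphenyl)-4-oxobutanoic acid | OC(=O)CCC(=O)c1cc(OC)c(O)cc1C | intermediate
4 | 4-(4-hydroxy-5-methoxy-2-methylphenyl)butanoic acid | OC(=O)CCCc1cc(OC)c(O)cc1C | intermediate
5 | 7-hydroxy-8-methoxy-5-methyl-3,4-dihydronaphthalen-1(2H)-one | O=C1CCCc2c(C)cc(O)c(OC)c12 | intermediate
6 | racemic 8-methoxy-1,5-dimethyl-1,2,3,4-tetrahydronaphthalene-1,7-diol | CC1(O)CCCc2c(C)cc(O)c(OC)c12 | intermediate (not isolated)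
7 | 1-methoxy-4,8-dimethyl-5,6-dihydronaphthalen-2-ol | CC1=CCCc2c(C)cc(O)c(OC)c12 | intermediate
8 | racemic 1,2-epoxy-8-methoxy-1,5-dimethyl-1,2,3,4-tetrahydronaphthalen-7-ol | CC12OC1CCc1c(C)cc(O)c(OC)c12 | intermediate (not isolated)
9 | racemic 7-hydroxy-8-methoxy-1,5-dimethyl-3,4-dihydronaphthalen-2(1H)-one | CC1C(=O)CCc2c(C)cc(O)c(OC)c12 | intermediate
10 | 8-methoxy-1,5-dimethyl-2,7-bis(trimethylsilyloxy)-3,4-dihydronaphthalene | CC1=C(O[Si](C)(C)C)CCc2c(C)cc(O[Si](C)(C)C)c(OC)c12 | intermediate
11 | (S)-1-(hydroxymethyl)-8-methoxy-1,5-dimethyl-7-(trimethylsilyloxy)-3,4-dihydronaphthalen-2(1H)-one | OC[C@@]1(C)C(=O)CCc2c(C)cc(O[Si](C)(C)C)c(OC)c12 | intermediate (not isolated)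
12 | (S)-7-hydroxy-1-(hydroxymethyl)-8-methoxy-1,5-dimethyl-3,4-dihydronaphthalen-2(1H)-one | OC[C@@]1(C)C(=O)CCc2c(C)cc(O)c(OC)c12 | intermediate
13 | (1'S)-1'-(hydroxymethyl)-8'-methoxy-1',5'-dimethyl-3',4'-dihydro-1'H-spiro[1,3-dioxolane-2,2'-naphthalen]-7'-ol | OC[C@@]1(C)C3(OCCO3)CCc2c(C)cc(O)c(OC)c12 | intermediate
14 | tricyclic o-quinone monoketal (C7 ketone, C5=C6 and C4a=C8a, C2 ethylene ketal, C8 mixed ketal with 8-OMe syn to the 1-CH3 and an 8-O–CH2–C1 bridge; 1S) | CO[C@]12OC[C@]3(C)C1=C(CCC34OCCO4)C(C)=CC2=O | intermediate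
15 | 4-bromobut-1-yne | C#CCCBr | starting material
16 | (E)-(4-bromo-2-methylbut-1-enyl)dimethylalane | BrCC/C(C)=C/[Al](C)C | intermediate (not isolated)
17 | ethyl (E)-5-bromo-3-methylpent-2-enoate | BrCC/C(C)=C/C(=O)OCC | intermediate
18 | (E)-5-bromo-3-methylpent-2-en-1-ol | BrCC/C(C)=C/CO | intermediate
19 | (E)-[(5-bromo-3-methylpent-2-en-1-yl)oxy](tert-butyl)diphenylsilane | BrCC/C(C)=C/CO[Si](c1ccccc1)(c1ccccc1)C(C)(C)C | intermediate
20 | (E)-[5-(tert-butyldiphenylsilyloxy)-3-methylpent-3-en-1-yl]magnesium bromide | Br[Mg]CC/C(C)=C/CO[Si](c1ccccc1)(c1ccccc1)C(C)(C)C | intermediate (not isolated)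
21 | bromomagnesium C7-enolate of the C5 conjugate adduct (chain at C5 syn to the 1-CH3) | CO[C@]12OC[C@]3(C)C1=C(CCC34OCCO4)[C@](C)(CC/C(C)=C/CO[Si](c4ccccc4)(c4ccccc4)C(C)(C)C)C=C2O[Mg]Br | intermediate (not isolated)
22 | conjugate-addition/methylation product (ketals of 14 retained; C5 quaternary with the chain syn to the 1-CH3; 6-CH3 anti to the chain; C7 ketone) | CO[C@]12OC[C@]3(C)C1=C(CCC34OCCO4)[C@](C)(CC/C(C)=C/CO[Si](c4ccccc4)(c4ccccc4)C(C)(C)C)[C@@H](C)C2=O | intermediate
23 | (1S,5S)-5-[(E)-5-(tert-butyldiphenylsilyloxy)-3-methylpent-3-enyl]-7-hydroxy-1-(hydroxymethyl)-1,5,6-trimethyl-3,4-dihydronaphthalene-2,8(1H,5H)-dione | OC[C@@]1(C)C(=O)CCC2=C1C(=O)C(O)=C(C)[C@@]2(C)CC/C(C)=C/CO[Si](c3ccccc3)(c3ccccc3)C(C)(C)C | intermediate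
24 | 7-O-acetyl derivative of 25 (bis-acetate) | CC(=O)OC[C@@]1(C)C(=O)CCC2=C1C(=O)C(OC(C)=O)=C(C)[C@@]2(C)CC/C(C)=C/CO[Si](c3ccccc3)(c3ccccc3)C(C)(C)C | intermediate (not isolated)
25 | [(1S,5S)-5-[(E)-5-(tert-butyldiphenylsilyloxy)-3-methylpent-3-enyl]-7-hydroxy-1,5,6-trimethyl-2,8-dioxo-1,2,3,4,5,8-hexahydronaphthalen-1-yl]methyl acetate | CC(=O)OC[C@@]1(C)C(=O)CCC2=C1C(=O)C(O)=C(C)[C@@]2(C)CC/C(C)=C/CO[Si](c3ccccc3)(c3ccccc3)C(C)(C)C | intermediate
26 | [(1S,5S)-7-hydroxy-5-[(E)-5-hydroxy-3-methylpent-3-enyl]-1,5,6-trimethyl-2,8-dioxo-1,2,3,4,5,8-hexahydronaphthalen-1-yl]methyl acetate | CC(=O)OC[C@@]1(C)C(=O)CCC2=C1C(=O)C(O)=C(C)[C@@]2(C)CC/C(C)=C/CO | target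

Total step count: 16. Longest linear sequence: 13 steps (steps 1–9 and 13–16).

Steps most likely to fail

1. Step 13 (Proposed new method). What may go wrong: single-electron transfer from the organometallic to the quinone monoketal with loss of alkoxide and rearomatisation, competing 1,2-addition to the C7 carbonyl, insufficient facial discrimination at C5 by the catalyst, or slow C-methylation of the magnesium enolate. Fallback (known chemistry; sets out from 14 and 19, returns at 22): Grignard reagent 20 is converted with stoichiometric CuBr·SMe2 into the organocopper reagent and added to 14 in the presence of Me3SiCl (chlorosilane-accelerated conjugate addition, established for hindered β,β-disubstituted enones). This should give the trimethylsilyl enol ether F1 together with its C5 epimer F2; the two are diastereomers, since C1 and C8 are fixed, and are separated by chromatography. F1 is then converted with MeLi into the lithium enolate and methylated with MeI to give 22.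

2. Step 7. What may go wrong: low conversion or poor face selection at the peri-hindered tetrasubstituted enol silane, or silylation of 9 toward C3 in step 6. Fallback (sets out from 9, returns at 12): a base-catalysed aldol reaction of 9 with aqueous formaldehyde (NaHCO3, THF–H2O; thermodynamic enolisation at the benzylic C1) gives the racemic hydroxymethyl ketone F3. Lipase-catalysed acylation with vinyl acetate (kinetic resolution; the enzyme is selected so that the R alcohol reacts) converts the unwanted enantiomer into the R acetate F4, and the unreacted S alcohol is 12.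

3. Step 14. What may go wrong: cleavage of the silyl ether before the hindered dioxolane and the α-keto ketal are fully hydrolysed, so that the two primary alcohols are no longer differentiated. Fallback (sets out from 22, returns at 23): exhaustive hydrolysis (aq. HCl, MeOH–THF, 40 °C) removes both ketals and the silyl group to give the diol F5. One equivalent of t-BuPh2SiCl with imidazole at −40 °C should then silylate only the unhindered allylic alcohol (the C1 CH2OH is neopentylic), which gives 23.

Further compounds
F1 | step 13 | trimethylsilyl enol ether of the C5 conjugate adduct (C5 configuration as in 22) | CO[C@]12OC[C@]3(C)C1=C(CCC34OCCO4)[C@](C)(CC/C(C)=C/CO[Si](c4ccccc4)(c4ccccc4)C(C)(C)C)C=C2O[Si](C)(C)C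
F2 | step 13 | C5 epimer of F1 | CO[C@]12OC[C@]3(C)C1=C(CCC34OCCO4)[C@@](C)(CC/C(C)=C/CO[Si](c4ccccc4)(c4ccccc4)C(C)(C)C)C=C2O[Si](C)(C)C
F3 | step 7 | racemic 7-hydroxy-1-(hydroxymethyl)-8-methoxy-1,5-dimethyl-3,4-dihydronaphthalen-2(1H)-one | OCC1(C)C(=O)CCc2c(C)cc(O)c(OC)c12
F4 | step 7 | (R)-(7-hydroxy-8-methoxy-1,5-dimethyl-2-oxo-1,2,3,4-tetrahydronaphthalen-1-yl)methyl acetate | CC(=O)OC[C@]1(C)C(=O)CCc2c(C)cc(O)c(OC)c12
F5 | step 14 | (1S,5S)-7-hydroxy-5-[(E)-5-hydroxy-3-methylpent-3-enyl]-1-(hydroxymethyl)-1,5,6-trimethyl-3,4-dihydronaphthalene-2,8(1H,5H)-dione | OC[C@@]1(C)C(=O)CCC2=C1C(=O)C(O)=C(C)[C@@]2(C)CC/C(C)=C/CO
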